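Retrosynthesis: the acyl–O bond of the C7' ester is cut first (side-chain acid 25). The epoxyquinone is traced back through its C3' dimethyl ketal to a 4-methoxyphenol, and C8=CH2 to a C8 ketone. Then C9–C11 (enolate benzylation), C3–C4 (ring A) and C1–C10 (conjugate addition) are cut while C4 is re-bonded to C7, which leads to (1R,5R)-verbenone.
Enabling feature: ring B (C5–C10) with its C8 oxygen, the C10 methyl group, the C5 stereocentre and the gem-dimethyl carbon C4 are all present in verbenone, where C4 is tied to C7 in a cyclobutane. C7 is alpha to C8=O, so a Lewis acid on that oxygen can release C4 as a tertiary cation; C7 is also a bridgehead, so only C9 can be enolised.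
Forward order: ring B is bought. The C1–C3 chain goes onto C10 and the arene onto C9, ring A closes as the cyclobutane opens, the arene is dearomatised and epoxidised, and the side chain is esterified on last.
Stereochemistry: C5 comes from verbenone and C10 from addition anti to the C4 bridge, and the trans ring fusion follows from these two. C9 is set by equilibration next to C8=O, C1'/C2' by a cinchona ammonium salt, and the side-chain carbinol by an esterase desymmetrisation.

Key step: step 9

Numbering: drimane numbering is used for all intermediates, verbenone included (C1–C10 decalin carbons, C11 benzylic CH2, C12 methylene carbon, C1'–C6' six-membered carbocycle, C7' its CH2O carbon). Alpha and beta refer to the usual drimane drawing (10-CH3 beta, 5-H alpha).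
Assumption: one of the two pseudoenantiomeric cinchona salts of step 14 is taken to deliver the peroxide to the face of 19 that gives the (1'R,2'S)-epoxide.

Step 1
Reactants: 1 (1R,5R)-(+)-verbenone; 2 1-(trimethylsilyl)propyne
Product: 4 silylpropargyl verbanone (4,6,6-trimethyl-4-[3-(trimethylsilyl)prop-2-ynyl]bicyclo[3.1.1]heptan-2-one; chain on C10 anti to the CMe2 bridge), via silyl enol ether 3 (not isolated)
Conditions: 2, n-BuLi, THF, −78 → −20 °C; CuBr·SMe2, LiCl, −78 °C; Me3SiCl, then 1, −78 → −30 °C; 1 M HCl, THF, 0 °C
Reagents that add atoms: chlorotrimethylsilane, C[Si](C)(C)Cl (its silyl group is held by 3 only)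
Why: Chlorosilane-accelerated 1,4-addition of an organocopper reagent to an enone, a reaction type that verbenone accepts; the silyl cap steers the ambident propargyl/allenyl copper species to bond through its CH2 end, and the reagent can reach C10 only from the face opposite the C4 gem-dimethyl bridge, which sets C10 (methyl beta, chain alpha and trans to C4).

Step 2
Reactants: 4 silylpropargyl verbanone
Product: 5 (Z)-silylallyl verbanone (4,6,6-trimethyl-4-[(Z)-3-(trimethylsilyl)prop-2-enyl]bicyclo[3.1.1]heptan-2-one)
Conditions: H2 (1 atm), Pd/CaCO3 poisoned with Pb(OAc)2, quinoline, hexane–EtOAc, rt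
Reagents that add atoms: none
Why: Syn semihydrogenation of a silylalkyne on poisoned palladium is the standard entry to Z-vinylsilanes and leaves the ketone and the cyclobutane untouched.

Step 3
Reactants: 6 2-hydroxy-5-methoxybenzaldehyde
Product: 7 2-(benzyloxy)-5-methoxybenzaldehyde
Conditions: BnBr, K2CO3, DMF, rt
Reagents that add atoms: benzyl bromide, BrCc1ccccc1
Why: Williamson ether synthesis on an acidic ortho-formyl phenol; the benzyl group later leaves in the same operation that saturates ring A.

Step 4
Reactants: 7 2-(benzyloxy)-5-methoxybenzaldehyde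
Product: 8 2-(benzyloxy)-4-bromo-5-methoxybenzaldehyde
Conditions: Br2, NaOAc, AcOH, rt
Reagents that add atoms: bromine, BrBr
Why: Electrophilic aromatic bromination goes to C4, ortho to the methoxy group and para to the formyl group, as in 2,5-dialkoxybenzaldehydes, and NaOAc takes up the HBr that could attack the benzyl ether.

Step 5
Reactants: 8 2-(benzyloxy)-4-bromo-5-methoxybenzaldehyde
Product: 9 methyl 5-(benzyloxy)-4-formyl-2-methoxybenzoate
Conditions: Pd(OAc)2 (5 mol%), dppf, CO (1 atm), Et3N, MeOH–DMF, 70 °C
Reagents that add atoms: carbon monoxide, [C-]#[O+]; methanol, CO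
Why: Palladium-catalysed alkoxycarbonylation of an aryl bromide (oxidative addition to zerovalent palladium, CO insertion, methanolysis) tolerates the aldehyde and both ethers.

Step 6
Reactants: 9 methyl 5-(benzyloxy)-4-formyl-2-methoxybenzoate
Product: 10 methyl 5-(benzyloxy)-4-(hydroxymethyl)-2-methoxybenzoate
Conditions: NaBH4, MeOH–THF, 0 °C
Reagents that add atoms: none
Why: Borohydride reduction is chemoselective for the aldehyde and leaves the aryl ester alone at this temperature.

Step 7
Reactants: 10 methyl 5-(benzyloxy)-4-(hydroxymethyl)-2-methoxybenzoate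
Product: 11 methyl 5-(benzyloxy)-4-(bromomethyl)-2-methoxybenzoate
Conditions: CBr4, PPh3, CH2Cl2, 0 °C
Reagents that add atoms: tetrabromomethane, BrC(Br)(Br)Br
Why: The Appel reaction converts a primary benzylic alcohol into the bromide under neutral conditions that spare the ester and the ethers.

Step 8
Reactants: 5 (Z)-silylallyl verbanone; 11 methyl 5-(benzyloxy)-4-(bromomethyl)-2-methoxybenzoate
Product: 13 benzylated (Z)-silylallyl verbanone (5 carrying on C9 and anti to the CMe2 bridge the CH2 of the 2-(benzyloxy)-5-methoxy-4-(methoxycarbonyl)phenyl group; 9-alpha arm), via lithium enolate 12 (not isolated)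
Conditions: LDA, THF, −78 °C; DMPU, then 11, −78 → −10 °C
Reagents that add atoms: lithium diisopropylamide, CC(C)[N-]C(C)C.[Li+] (its lithium is held by 12 only)
Why: Kinetic enolate alkylation (SN2 on a reactive benzylic bromide) in which C7, a bridgehead whose enolate would break Bredt's rule, cannot be deprotonated, so that only C9 reacts; the bromide approaches anti to the gem-dimethyl bridge and gives the 9-alpha arm, a centre that is corrected in step 9.

Step 9
Reactants: 13 benzylated (Z)-silylallyl verbanone
Product: 15 trans-decalone (11-aryl-12-nordrim-2-en-8-one; 5-alpha-H; 10-beta-CH3; equatorial 9-beta arm; aryl = 2-(benzyloxy)-5-methoxy-4-(methoxycarbonyl)phenyl), via 9-epi ketone 14 (not isolated)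
Conditions: SnCl4 (3 equiv), CH2Cl2, −78 → 0 °C; aqueous work-up; crude 14, NaOMe (cat.), MeOH, rt
Reagents that add atoms: none
Why: Proposed new method: SnCl4 bound to the C8 carbonyl oxygen should break the strained C4–C7 bond heterolytically, because of the two cyclobutane bonds at the alpha-carbon C7 only this one leaves a tertiary cation (C4) beside the tin enolate (C7=C8); once ring B, now a free half-chair, has inverted so that the C5–C4 and C10–C1 bonds pass from anti to gauche, the cation is taken up by the silicon-bearing carbon C3. Ring A closes in the 6-endo-trig mode through the new C3–C4 bond, the charge arrives at C2 beta to silicon, and loss of Me3SiCl leaves the C2=C3 olefin; the Z geometry matters, since only a silyl group cis to C1 comes to lie pseudoaxial and parallel to the empty orbital at C2 within the forming six-membered ring. The closest known reactions are the SnCl4-induced opening of 4-aryl-6,6-dimethylbicyclo[3.1.1]heptan-2-ones with capture of the same kind of cation by a phenol oxygen, the opening of nopinone-type ketones by HCl or Me3SiI, and vinylsilane-terminated cation-olefin cyclisations, but the merger with a carbon terminator is without example. The ring closure creates no stereocentre: C5 and C10 are in place and, as their two ring-forming bonds stand trans on ring B, only the trans-decalin can arise, whereas C9, whose arm is axial in 14, is brought to the equatorial 9-beta configuration by NaOMe through the C8–C9 enolate. The step needs closure to outrun proton loss and chloride capture, and it is helped by the fact that the tertiary chloride and the isopropenyl isomer should re-ionise under SnCl4 and the HCl set free, while desilylation is irreversible. The arene stays out because its ester, chelated to one equivalent of SnCl4 together with the neighbouring methoxy group, deactivates it and because its attack would need a seven-membered ring.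

Step 10
Reactants: 15 trans-decalone
Product: 16 saturated keto phenol (11-aryl-12-nordriman-8-one; aryl = 2-hydroxy-5-methoxy-4-(methoxycarbonyl)phenyl)
Conditions: H2 (3 atm), Pd/C, EtOAc, rt
Reagents that add atoms: none
Why: Heterogeneous hydrogenation saturates the cis-disubstituted C2=C3 olefin and hydrogenolyses the aryl benzyl ether in one operation, while the hindered ketone and the ester are inert and no stereocentre is formed.

Step 11
Reactants: 16 saturated keto phenol
Product: 17 methylene phenol ester (11-aryldrim-8(12)-ene; aryl = 2-hydroxy-5-methoxy-4-(methoxycarbonyl)phenyl)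
Conditions: Ph3PCH3Br, KOt-Bu (excess ylide), toluene–THF, rt → 60 °C
Reagents that add atoms: methyltriphenylphosphonium bromide, C[P+](c1ccccc1)(c1ccccc1)c1ccccc1.[Br-]
Why: Wittig methylenation in which the first equivalent of ylide turns the phenol (partly closed onto C8 as a hemiketal) into the phenoxide, which frees the ketone as in the olefination of lactols and makes the aryl ester less electrophilic, while C9 already holds its thermodynamically preferred equatorial configuration under the basic conditions.

Step 12
Reactants: 17 methylene phenol ester
Product: 18 phenol benzylic alcohol (11-aryldrim-8(12)-ene; aryl = 2-hydroxy-4-(hydroxymethyl)-5-methoxyphenyl)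
Conditions: LiAlH4, THF, 0 °C
Reagents that add atoms: none
Why: Hydride reduction takes the aryl ester to the benzylic alcohol, and neither the aluminium phenoxide nor the isolated 1,1-disubstituted olefin reacts.

Step 13
Reactants: 18 phenol benzylic alcohol
Product: 19 quinone monoketal (2-(drim-8(12)-en-11-yl)-5-(hydroxymethyl)-4,4-dimethoxycyclohexa-2,5-dienone)
Conditions: PhI(OAc)2, MeOH, 0 °C
Reagents that add atoms: methanol, CO
Why: Oxidative dearomatisation of a 4-methoxyphenol by a trivalent iodine reagent, in which methanol adds para to the phenol oxygen at the methoxy-bearing C3', so that the ketal lies beside C4' and the free carbonyl (C6') beside C1', while PhI(OAc)2 alone oxidises neither the primary alcohol nor the olefin.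

Step 14
Reactants: 19 quinone monoketal
Product: 20 epoxy ketal alcohol ((1'R,2'S)-1',2'-epoxide of 19)
Conditions: t-BuOOH, aq NaOH, N-benzylcinchonidinium or N-benzylcinchoninium chloride (10 mol%, the one that delivers the (1'R,2'S)-epoxide), toluene, 0 °C → rt
Reagents that add atoms: tert-butyl hydroperoxide, CC(C)(C)OO
Why: Weitz–Scheffer epoxidation under chiral phase-transfer catalysis, known for quinone monoketals and 2-alkylquinones, in which the peroxide anion adds to C2', the only unsubstituted beta-carbon of the dienone (C4' is fully substituted), so that C1'=C2' is epoxidised; the face is chosen by the ion-paired cinchona cation, and any minor isomer is a diastereomer that chromatography should remove.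

Step 15
Reactants: 21 3-hydroxy-3-methylglutaric acid
Product: 22 dimethyl 3-hydroxy-3-methylglutarate
Conditions: MeI, K2CO3, DMF, rt
Reagents that add atoms: iodomethane, CI
Why: Alkylative esterification of the dicarboxylate (SN2 on MeI) avoids the acid that could dehydrate the tertiary alcohol.

Step 16
Reactants: 22 dimethyl 3-hydroxy-3-methylglutarate
Product: 23 (S)-3-hydroxy-5-methoxy-3-methyl-5-oxopentanoic acid
Conditions: pig liver esterase, pH 7 phosphate buffer, rt, pH held with 1 M NaOH; then HCl to pH 2
Reagents that add atoms: water, O
Why: Enzymatic desymmetrisation of a prochiral diester, in which pig liver esterase is known to hydrolyse only one ester group of this very substrate, sets the carbinol centre as S.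

Step 17
Reactants: 23 (S)-half ester
Product: 24 (R)-1-tert-butyl 5-methyl 3-hydroxy-3-methylpentanedioate
Conditions: t-BuOC(=NH)CCl3, CH2Cl2–cyclohexane, rt
Reagents that add atoms: tert-butyl 2,2,2-trichloroacetimidate, CC(C)(C)OC(=N)C(Cl)(Cl)Cl
Why: Carboxylic acids are tert-butylated by the trichloroacetimidate without added catalyst (protonation of the imidate, then transfer of the tert-butyl cation), and the tertiary alcohol and the stereocentre are not touched, the descriptor changing only through the priority rules.

Step 18
Reactants: 24 (R)-mixed diester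
Product: 25 (R)-5-tert-butoxy-3-hydroxy-3-methyl-5-oxopentanoic acid
Conditions: LiOH, THF–H2O, 0 °C; then 1 M HCl to pH 3
Reagents that add atoms: lithium hydroxide, [Li+].[OH-]
Why: Saponification tells the two esters apart sterically (methyl fast, tert-butyl inert), so that the arm that was an ester in 23 becomes the free acid, and at no point are both arms free, which would make the molecule achiral.

Step 19
Reactants: 20 epoxy ketal alcohol; 25 (R)-acid
Product: 26 protected ester (C7' ester of 20 with 25)
Conditions: DCC, DMAP (cat.), CH2Cl2, 0 °C → rt
Reagents that add atoms: none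
Why: Steglich esterification of an unhindered primary allylic alcohol, in which the tertiary hydroxyl of 25 is too hindered to compete and the masked epoxyquinone is not attacked by DMAP.

Step 20
Reactants: 26 protected ester
Product: 28 silyl ether acid (26 with free CO2H in place of CO2t-Bu and OSiEt3 in place of the tertiary OH), via bis-silyl derivative 27 (not isolated)
Conditions: Et3SiOTf, 2,6-lutidine, CH2Cl2, 0 °C; pH 7 buffer work-up
Reagents that add atoms: triethylsilyl trifluoromethanesulfonate, CC[Si](CC)(CC)OS(=O)(=O)C(F)(F)F
Why: Silyl triflate-mediated cleavage of a tert-butyl ester (O-silylation, loss of isobutene) runs under lutidine buffering and so spares the exocyclic olefin that trifluoroacetic acid would isomerise, while the tertiary alcohol is silylated on the way, the silyl ester falls off on work-up, and ketals of ketones are known to survive this reagent pair.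

Step 21
Reactants: 28 silyl ether acid
Product: 29 4'-oxomacrophorin D
Conditions: 48% aq HF, MeCN, 0 °C → rt
Reagents that add atoms: water, O
Why: Aqueous HF in acetonitrile, a usual reagent for unmasking epoxyquinones from their monoketals, hydrolyses the dimethyl ketal and removes the triethylsilyl ether in one operation and is too weak an acid to protonate the C8 methylene group or to open the electron-poor epoxide.

Compound list
1 | (1R,5R)-(+)-verbenone | CC1=CC(=O)[C@@H]2C[C@H]1C2(C)C | starting material
2 | 1-(trimethylsilyl)propyne | CC#C[Si](C)(C)C | starting material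
3 | trimethylsilyl enol ether of 4 (C8–OSiMe3, C8=C9) | C[C@@]1(CC#C[Si](C)(C)C)C=C(O[Si](C)(C)C)[C@@H]2C[C@H]1C2(C)C | intermediate
4 | silylpropargyl verbanone, chain on C10 anti to the CMe2 bridge | C[C@@]1(CC#C[Si](C)(C)C)CC(=O)[C@@H]2C[C@H]1C2(C)C | intermediate
5 | (Z)-silylallyl verbanone | C[C@@]1(C/C=C\[Si](C)(C)C)CC(=O)[C@@H]2C[C@H]1C2(C)C | intermediate
6 | 2-hydroxy-5-methoxybenzaldehyde | COc1ccc(O)c(C=O)c1 | starting material
7 | 2-(benzyloxy)-5-methoxybenzaldehyde | COc1ccc(OCc2ccccc2)c(C=O)c1 | intermediate
8 | 2-(benzyloxy)-4-bromo-5-methoxybenzaldehyde | COc1cc(C=O)c(OCc2ccccc2)cc1Br | intermediate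
9 | methyl 5-(benzyloxy)-4-formyl-2-methoxybenzoate | COc1cc(C=O)c(OCc2ccccc2)cc1C(=O)OC | intermediate
10 | methyl 5-(benzyloxy)-4-(hydroxymethyl)-2-methoxybenzoate | COc1cc(CO)c(OCc2ccccc2)cc1C(=O)OC | intermediate
11 | methyl 5-(benzyloxy)-4-(bromomethyl)-2-methoxybenzoate | COc1cc(CBr)c(OCc2ccccc2)cc1C(=O)OC | intermediate
12 | lithium C8–C9 enolate of 5 | C[C@@]1(C/C=C\[Si](C)(C)C)C=C(O[Li])[C@@H]2C[C@H]1C2(C)C | intermediate
13 | benzylated (Z)-silylallyl verbanone, 9-alpha arm (key-step precursor) | C[C@@]1(C/C=C\[Si](C)(C)C)[C@H](Cc3cc(OC)c(C(=O)OC)cc3OCc3ccccc3)C(=O)[C@@H]2C[C@H]1C2(C)C | intermediate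
14 | 9-epi trans-decalone (axial 9-alpha arm) | O=C1CC[C@H]2C(C)(C)C=CC[C@]2(C)[C@@H]1Cc1cc(OC)c(C(=O)OC)cc1OCc1ccccc1 | intermediate
15 | trans-decalone, 11-aryl-12-nordrim-2-en-8-one, equatorial 9-beta arm (key-step product) | O=C1CC[C@H]2C(C)(C)C=CC[C@]2(C)[C@H]1Cc1cc(OC)c(C(=O)OC)cc1OCc1ccccc1 | intermediate
16 | saturated keto phenol | O=C1CC[C@H]2C(C)(C)CCC[C@]2(C)[C@H]1Cc1cc(OC)c(C(=O)OC)cc1O | intermediate
17 | methylene phenol ester | C=C1CC[C@H]2C(C)(C)CCC[C@]2(C)[C@H]1Cc1cc(OC)c(C(=O)OC)cc1O | intermediate
18 | phenol benzylic alcohol | C=C1CC[C@H]2C(C)(C)CCC[C@]2(C)[C@H]1Cc1cc(OC)c(CO)cc1O | intermediate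
19 | quinone monoketal | C=C1CC[C@H]2C(C)(C)CCC[C@]2(C)[C@H]1CC1=CC(OC)(OC)C(CO)=CC1=O | intermediate
20 | (1'R,2'S)-epoxy ketal alcohol | C=C1CC[C@H]2C(C)(C)CCC[C@]2(C)[C@H]1C[C@@]12O[C@@H]1C(OC)(OC)C(CO)=CC2=O | intermediate
21 | 3-hydroxy-3-methylglutaric acid | CC(O)(CC(=O)O)CC(=O)O | starting material
22 | dimethyl 3-hydroxy-3-methylglutarate | COC(=O)CC(C)(O)CC(=O)OC | intermediate
23 | (S)-3-hydroxy-5-methoxy-3-methyl-5-oxopentanoic acid | COC(=O)C[C@@](C)(O)CC(=O)O | intermediate
24 | (R)-1-tert-butyl 5-methyl 3-hydroxy-3-methylpentanedioate | COC(=O)C[C@@](C)(O)CC(=O)OC(C)(C)C | intermediate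
25 | (R)-5-tert-butoxy-3-hydroxy-3-methyl-5-oxopentanoic acid | OC(=O)C[C@@](C)(O)CC(=O)OC(C)(C)C | intermediate
26 | protected ester (ketal, tert-butyl ester) | C=C1CC[C@H]2C(C)(C)CCC[C@]2(C)[C@H]1C[C@@]12O[C@@H]1C(OC)(OC)C(COC(=O)C[C@@](C)(O)CC(=O)OC(C)(C)C)=CC2=O | intermediate
27 | bis-silyl derivative (triethylsilyl ether and triethylsilyl ester) | C=C1CC[C@H]2C(C)(C)CCC[C@]2(C)[C@H]1C[C@@]12O[C@@H]1C(OC)(OC)C(COC(=O)C[C@@](C)(O[Si](CC)(CC)CC)CC(=O)O[Si](CC)(CC)CC)=CC2=O | intermediate
28 | silyl ether acid | C=C1CC[C@H]2C(C)(C)CCC[C@]2(C)[C@H]1C[C@@]12O[C@@H]1C(OC)(OC)C(COC(=O)C[C@@](C)(O[Si](CC)(CC)CC)CC(=O)O)=CC2=O | intermediate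
29 | 4'-oxomacrophorin D | C=C1CC[C@H]2C(C)(C)CCC[C@]2(C)[C@H]1C[C@@]12O[C@@H]1C(=O)C(COC(=O)C[C@@](C)(O)CC(=O)O)=CC2=O | target

Total step count: 21. Longest linear sequence: 15 steps (from 6: steps 3–14 and 19–21).

Steps most likely to fail

1. Step 9. The C4 cation may lose a proton or collapse with chloride faster than ring B inverts and ring A closes. The vinylsilane may be protodesilylated by the HCl that builds up, and the benzyl ether may be eroded by the Lewis acid. Fallback: the two events are uncoupled.
- Setting out from 13, Me3SiI (CH2Cl2, 0 °C) opens the cyclobutane in the way known for nopinone-type ketones. This gives the ring-opened tertiary iodide silyl enol ether F1.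
- DBU removes HI and dilute acid frees the ketone, which gives the isopropenyl cyclohexanone F2.
- The 1,1-disubstituted olefin of F2 is protonated with SnCl4 and a phenol as proton source (CH2Cl2, −78 °C). This is a classical proton-initiated cation-olefin cyclisation with a vinylsilane terminator, and it regenerates the C4 cation on a conformationally relaxed ring B.
- The cyclisation leads to 14, where the route is rejoined.

2. Step 1. The copper reagent may add 1,2, transfer its allenyl terminus, or fail to add at the fully substituted and shielded beta-carbon C10. Fallback: activation of the enone instead of the nucleophile.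
- Setting out from 1, allenyltributylstannane and TiCl4 (CH2Cl2, −78 °C) transfer a propargyl group in the SE2' sense. This is a known conjugate propargylation that also builds quaternary carbons.
- Attack again anti to the bridge gives the propargyl verbanone F3.
- Double deprotonation with LiHMDS and quenching with Me3SiCl silylates both the acetylide and the enolate. This gives 3, and the acidic work-up of step 1 carries it on to 4.

3. Step 14. Facial selectivity may be poor if the ion-paired catalyst and the bulky drimane residue are mismatched, and the free hydroxyl group may loosen the ion pair. Fallback: the oxidant is anchored to the substrate instead of being delivered by an ion pair.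
- Setting out from 19, trityl hydroperoxide is deprotonated with NaHMDS in the presence of a diisopropyl tartrate (toluene, −50 °C).
- The free C7' hydroxyl serves as the binding site. This is the known hydroxyl-directed, tartrate-mediated nucleophilic epoxidation of hydroxymethyl quinone monoketals.
- The enantiomer of the tartrate is chosen for the (1'R,2'S) face, and the route is rejoined at 20 without any new compound.

Further compounds
F1 | step 9 | ring-opened tertiary iodide silyl enol ether (C8–OSiMe3, C7=C8, C4–I) | C[Si](C)(C)OC1=CC[C@@H](C(C)(C)I)[C@](C)(C/C=C\[Si](C)(C)C)[C@@H]1Cc1cc(OC)c(C(=O)OC)cc1OCc1ccccc1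
F2 | step 9 | isopropenyl cyclohexanone (ring B with C5 isopropenyl, C10 methyl and (Z)-silylallyl, C9 arm) | O=C1CC[C@@H](C(C)=C)[C@](C)(C/C=C\[Si](C)(C)C)[C@@H]1Cc1cc(OC)c(C(=O)OC)cc1OCc1ccccc1
F3 | step 1 | propargyl verbanone (4,6,6-trimethyl-4-(prop-2-ynyl)bicyclo[3.1.1]heptan-2-one, chain anti to the bridge) | C[C@@]1(CC#C)CC(=O)[C@@H]2C[C@H]1C2(C)C
F0 | step 14 | none | none
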